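**Retrosynthetic overview**

1. With the side chain numbered C1′ (benzylic CH2) to C16′, the C4′–C3′ bond is made in a palladium-catalysed enantioselective three-component (conjunctive) cross-coupling: a bis(alkenyl)borate, built from a C14 trienyl pinacol boronate and CH2=CHMgBr, is coupled with an aryl-bearing (E)-alkenyl bromide. In the same operation the trienyl group shifts from boron to C5′ (C5′–C6′ bond), C5′ is set as (S), and oxidation of the C5′–B bond gives the carbinol.
2. Enabling feature: the two-carbon unit C4′H2–C5′H(OH) sits between two trisubstituted (E)-alkenes (C2′=C3′ and C6′=C7′) with the oxygen on the carbon next to C6′. This is the pattern a vinyl–boron unit acquires when an alkenyl group migrates to its boron-bearing carbon, an alkenyl electrophile adds to its terminal carbon and the C–B bond is oxidised.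
3. Boronate half: (E)-geranylacetone → terminal alkyne → zirconium-catalysed methylalumination/iodination → alkenyl boronate. Bromide half: 4-methoxy-2-methylphenol → ortho-formylation, O-methylation, reduction, bromination, copper-catalysed propynylation, hydrozirconation/bromination.
4. End game: oxidative demethylation of the hydroquinone dimethyl ether to the quinone, then reduction to the hydroquinone. No ring is formed in the route; the benzene ring is bought with its oxygen/methyl pattern in place.

Key step: step 10

Remark: in step 10 the sense of induction is ligand-controlled; the MandyPhos antipode meant is the one that gives the (S) C5′–B centre (both antipodes are available), and the assignment should be confirmed on the first run.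

**Route**

Step 1
Reactants: 1 (5E)-6,10-dimethylundeca-5,9-dien-2-one ((E)-geranylacetone)
Product: 3 (5E)-6,10-dimethylundeca-5,9-dien-1-yne, via enol phosphate 2 (not isolated)
Conditions: LiN(i-Pr)2 (1.05 equiv), THF, −78 °C; ClP(O)(OEt)2, −78 °C to rt; then LiN(i-Pr)2 (2.3 equiv), −78 °C to rt; H2O
Reagents that add atoms: none
Why: Kinetic deprotonation at the methyl group, O-phosphorylation and base-induced elimination of the enol phosphate (Negishi conversion of a methyl ketone into a terminal alkyne) should give the alkyne without touching the skipped (E)-alkene.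

Step 2
Reactants: 3 (5E)-6,10-dimethylundeca-5,9-dien-1-yne
Product: 5 (1E,5E)-1-iodo-2,6,10-trimethylundeca-1,5,9-triene, via alkenylalane 4 (not isolated)
Conditions: Me3Al (2 equiv), Cp2ZrCl2 (0.25 equiv), CH2Cl2, 0 °C to rt; then I2, THF, −30 °C to 0 °C
Reagents that add atoms: trimethylaluminium C[Al](C)C; iodine II
Why: Negishi zirconium-catalysed carboalumination adds methyl and aluminium syn across the terminal alkyne with aluminium on the terminal carbon, and iodinolysis of the C–Al bond with retention should fix the (E)-trisubstituted alkene.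

Step 3
Reactants: 5 (1E,5E)-1-iodo-2,6,10-trimethylundeca-1,5,9-triene
Product: 7 4,4,5,5-tetramethyl-2-[(1E,5E)-2,6,10-trimethylundeca-1,5,9-trien-1-yl]-1,3,2-dioxaborolane, via alkenyllithium 6 (not isolated)
Conditions: t-BuLi (2.1 equiv), Et2O, −78 °C; then 2-isopropoxy-4,4,5,5-tetramethyl-1,3,2-dioxaborolane, −78 °C to rt; aq. NH4Cl
Reagents that add atoms: 2-isopropoxy-4,4,5,5-tetramethyl-1,3,2-dioxaborolane CC(C)OB1OC(C)(C)C(C)(C)O1
Why: Lithium–iodine exchange of an alkenyl iodide proceeds with retention of geometry and the alkenyllithium is trapped at boron by the alkoxyboronate (borylation of an organolithium).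

Step 4
Reactants: 8 4-methoxy-2-methylphenol
Product: 9 2-hydroxy-5-methoxy-3-methylbenzaldehyde
Conditions: MgCl2, Et3N, (CH2O)n, MeCN, reflux; aq. HCl
Reagents that add atoms: paraformaldehyde (as formaldehyde) C=O
Why: Magnesium phenoxide-directed ortho-formylation (Casnati–Skattebøl formylation) can only attack the single free position ortho to the hydroxyl group.

Step 5
Reactants: 9 2-hydroxy-5-methoxy-3-methylbenzaldehyde
Product: 10 2,5-dimethoxy-3-methylbenzaldehyde
Conditions: MeI, K2CO3, DMF, rt to 40 °C
Reagents that add atoms: iodomethane CI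
Why: Williamson ether synthesis on the phenoxide should proceed cleanly once the hydrogen-bonded phenol is deprotonated in the dipolar solvent.

Step 6
Reactants: 10 2,5-dimethoxy-3-methylbenzaldehyde
Product: 11 (2,5-dimethoxy-3-methylphenyl)methanol
Conditions: NaBH4, MeOH, 0 °C
Reagents that add atoms: none
Why: Borohydride reduction of an aromatic aldehyde to the benzylic alcohol is chemoselective and leaves the aryl ethers untouched.

Step 7
Reactants: 11 (2,5-dimethoxy-3-methylphenyl)methanol
Product: 12 1-(bromomethyl)-2,5-dimethoxy-3-methylbenzene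
Conditions: PBr3 (0.4 equiv), CH2Cl2, 0 °C
Reagents that add atoms: phosphorus tribromide BrP(Br)Br
Why: Bromination of a primary benzylic alcohol with PBr3 (bromide displacement on the phosphite ester) should be fast at 0 °C, and the electron-rich bromide is used without storage.

Step 8
Reactants: 12 1-(bromomethyl)-2,5-dimethoxy-3-methylbenzene
Product: 13 1-(but-2-yn-1-yl)-2,5-dimethoxy-3-methylbenzene
Conditions: CH3C≡CMgBr (1.5 equiv), CuI (10 mol %), THF, 0 °C to rt
Reagents that add atoms: prop-1-ynylmagnesium bromide CC#C[Mg]Br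
Why: Copper-catalysed cross-coupling of an alkynylmagnesium halide with a benzylic bromide should give the skipped aryl alkyne, the mild temperature keeping it from isomerising to the allene.

Step 9
Reactants: 13 1-(but-2-yn-1-yl)-2,5-dimethoxy-3-methylbenzene
Product: 15 1-[(2E)-3-bromobut-2-en-1-yl]-2,5-dimethoxy-3-methylbenzene, via alkenylzirconocene 14 (not isolated)
Conditions: Cp2Zr(H)Cl (2.5 equiv), THF, 50 °C; then N-bromosuccinimide, 0 °C
Reagents that add atoms: N-bromosuccinimide O=C1CCC(=O)N1Br
Why: Hydrozirconation with excess Cp2Zr(H)Cl at 50 °C adds H and Zr syn and equilibrates the metal to the less hindered, methyl-bearing alkyne carbon, and bromodezirconation with retention should give the (E)-alkenyl bromide.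

Step 10
Reactants: 7 4,4,5,5-tetramethyl-2-[(1E,5E)-2,6,10-trimethylundeca-1,5,9-trien-1-yl]-1,3,2-dioxaborolane; 15 1-[(2E)-3-bromobut-2-en-1-yl]-2,5-dimethoxy-3-methylbenzene
Product: 18 (2E,5S,6E,10E)-1-(2,5-dimethoxy-3-methylphenyl)-3,7,11,15-tetramethylhexadeca-2,6,10,14-tetraen-5-ol, via vinylborate complex 16 (not isolated), via allylic boronate 17 (not isolated)
Conditions: 7 (1.2 equiv), CH2=CHMgBr (1.2 equiv), NaOSO2CF3 (3 equiv), THF, 0 °C to rt; then Pd(OAc)2 (3 mol %), MandyPhos {1,1′-bis[bis(4-methoxy-3,5-dimethylphenyl)phosphino]-2,2′-bis[α-(dimethylamino)benzyl]ferrocene, antipode giving the (S) product} (3.6 mol %), 15 (1.0 equiv), THF, 60 °C; then 3 M NaOH, 30% H2O2, 0 °C to rt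
Reagents that add atoms: vinylmagnesium bromide C=C[Mg]Br; hydrogen peroxide OO
Why: Addition of CH2=CHMgBr to boronate 7 gives the four-coordinate bis(alkenyl)borate 16; oxidative addition of bromide 15 to zerovalent palladium and bromide removal by NaOSO2CF3 give a cationic alkenylpalladium species (divalent palladium) that binds the unsubstituted vinyl group of 16 and triggers a 1,2-metallate shift of the trisubstituted alkenyl group from boron to the adjacent carbon (C5′–C6′ bond), after which reductive elimination forms the C4′–C3′ bond to give allylic boronate 17, oxidised in the same flask with retention to alcohol 18. The closest known reaction type is the palladium/MandyPhos-catalysed enantioselective conjunctive cross-coupling of magnesium-derived bis(alkenyl)borates with sp2 halides in the presence of NaOSO2CF3, which delivers α-chiral allylic boronic esters. No ring is closed. The C5′ stereocentre is set under catalyst control in the metallate shift, the chiral diphosphine selecting the face of the vinyl group that palladium binds, and the stereoretentive C–B oxidation transfers that configuration to the carbinol. The step needs (a) migration of the trisubstituted alkenyl group and not of vinyl, secured because only the unsubstituted vinyl group is an unhindered π-ligand for palladium, (b) metallate shift in preference to direct Suzuki-type alkenyl transfer, favoured by the wide-bite-angle ligand and a halide-free cationic palladium, and (c) retention of both alkene geometries, which follows because the migrating and the palladium-bound sp2 carbons keep their substituent arrangement throughout.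

Step 11
Reactants: 18 (2E,5S,6E,10E)-1-(2,5-dimethoxy-3-methylphenyl)-3,7,11,15-tetramethylhexadeca-2,6,10,14-tetraen-5-ol
Product: 19 2-[(2E,5S,6E,10E)-5-hydroxy-3,7,11,15-tetramethylhexadeca-2,6,10,14-tetraen-1-yl]-6-methylcyclohexa-2,5-diene-1,4-dione
Conditions: (NH4)2Ce(NO3)6 (2.5 equiv), MeCN/H2O (2:1), 0 °C, 15 min
Reagents that add atoms: water O
Why: Oxidative demethylation of the 1,4-dimethoxyarene by the tetravalent cerium salt proceeds through the arene radical cation and hydration to the para-quinone, and the electron-rich arene should be oxidised far faster at 0 °C than the isolated alkenes or the secondary alcohol.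

Step 12
Reactants: 19 2-[(2E,5S,6E,10E)-5-hydroxy-3,7,11,15-tetramethylhexadeca-2,6,10,14-tetraen-1-yl]-6-methylcyclohexa-2,5-diene-1,4-dione
Product: 20 2-[(2E,5S,6E,10E)-5-hydroxy-3,7,11,15-tetramethylhexadeca-2,6,10,14-tetraen-1-yl]-6-methylbenzene-1,4-diol
Conditions: Na2S2O4, Et2O/H2O, rt, argon
Reagents that add atoms: none
Why: Dithionite reduction of a quinone to the hydroquinone is a mild two-electron, two-proton transfer that should leave the alkenes and the allylic alcohol untouched.

**Compound list**

1 | (5E)-6,10-dimethylundeca-5,9-dien-2-one ((E)-geranylacetone) | CC(=O)CC/C=C(\C)CCC=C(C)C | starting material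
2 | diethyl (5E)-6,10-dimethylundeca-1,5,9-trien-2-yl phosphate | C=C(OP(=O)(OCC)OCC)CC/C=C(\C)CCC=C(C)C | intermediate
3 | (5E)-6,10-dimethylundeca-5,9-dien-1-yne | C#CCC/C=C(\C)CCC=C(C)C | intermediate
4 | dimethyl[(1E,5E)-2,6,10-trimethylundeca-1,5,9-trien-1-yl]alumane | C[Al](C)/C=C(\C)CC/C=C(\C)CCC=C(C)C | intermediate
5 | (1E,5E)-1-iodo-2,6,10-trimethylundeca-1,5,9-triene | I/C=C(\C)CC/C=C(\C)CCC=C(C)C | intermediate
6 | [(1E,5E)-2,6,10-trimethylundeca-1,5,9-trien-1-yl]lithium | [Li]/C=C(\C)CC/C=C(\C)CCC=C(C)C | intermediate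
7 | 4,4,5,5-tetramethyl-2-[(1E,5E)-2,6,10-trimethylundeca-1,5,9-trien-1-yl]-1,3,2-dioxaborolane | CC1(C)OB(/C=C(\C)CC/C=C(\C)CCC=C(C)C)OC1(C)C | intermediate
8 | 4-methoxy-2-methylphenol | COc1ccc(O)c(C)c1 | starting material
9 | 2-hydroxy-5-methoxy-3-methylbenzaldehyde | COc1cc(C)c(O)c(C=O)c1 | intermediate
10 | 2,5-dimethoxy-3-methylbenzaldehyde | COc1cc(C)c(OC)c(C=O)c1 | intermediate
11 | (2,5-dimethoxy-3-methylphenyl)methanol | COc1cc(C)c(OC)c(CO)c1 | intermediate
12 | 1-(bromomethyl)-2,5-dimethoxy-3-methylbenzene | COc1cc(C)c(OC)c(CBr)c1 | intermediate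
13 | 1-(but-2-yn-1-yl)-2,5-dimethoxy-3-methylbenzene | CC#CCc1cc(OC)cc(C)c1OC | intermediate
14 | chlorobis(cyclopentadienyl)[(2E)-4-(2,5-dimethoxy-3-methylphenyl)but-2-en-2-yl]zirconium | C/C(=C\Cc1cc(OC)cc(C)c1OC)[Zr](Cl)(C1C=CC=C1)C1C=CC=C1 | intermediate
15 | 1-[(2E)-3-bromobut-2-en-1-yl]-2,5-dimethoxy-3-methylbenzene | C/C(Br)=C\Cc1cc(OC)cc(C)c1OC | intermediate
16 | bromomagnesium ethenyl(pinacolato)[(1E,5E)-2,6,10-trimethylundeca-1,5,9-trien-1-yl]borate | C=C[B-]1(/C=C(\C)CC/C=C(\C)CCC=C(C)C)OC(C)(C)C(C)(C)O1.[Mg+]Br | intermediate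
17 | 2-[(2E,5S,6E,10E)-1-(2,5-dimethoxy-3-methylphenyl)-3,7,11,15-tetramethylhexadeca-2,6,10,14-tetraen-5-yl]-4,4,5,5-tetramethyl-1,3,2-dioxaborolane | CC(C)=CCC/C(C)=C/CC/C(C)=C/[C@@H](B1OC(C)(C)C(C)(C)O1)C/C(C)=C/Cc1cc(OC)cc(C)c1OC | intermediate
18 | (2E,5S,6E,10E)-1-(2,5-dimethoxy-3-methylphenyl)-3,7,11,15-tetramethylhexadeca-2,6,10,14-tetraen-5-ol | CC(C)=CCC/C(C)=C/CC/C(C)=C/[C@@H](O)C/C(C)=C/Cc1cc(OC)cc(C)c1OC | intermediate
19 | 2-[(2E,5S,6E,10E)-5-hydroxy-3,7,11,15-tetramethylhexadeca-2,6,10,14-tetraen-1-yl]-6-methylcyclohexa-2,5-diene-1,4-dione | CC(C)=CCC/C(C)=C/CC/C(C)=C/[C@@H](O)C/C(C)=C/CC1=CC(=O)C=C(C)C1=O | intermediate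
20 | 2-[(2E,5S,6E,10E)-5-hydroxy-3,7,11,15-tetramethylhexadeca-2,6,10,14-tetraen-1-yl]-6-methylbenzene-1,4-diol | CC(C)=CCC/C(C)=C/CC/C(C)=C/[C@@H](O)C/C(C)=C/Cc1cc(O)cc(C)c1O | target

**Step count and risks**

Total step count: 12. Longest linear sequence: 9 steps (steps 4 to 12, from 4-methoxy-2-methylphenol); the boronate branch adds 3 steps (steps 1 to 3).

Steps most likely to fail:

1. Step 10. What may go wrong: direct alkenyl transfer from boron to palladium (Suzuki-type coupling) outrunning the metallate shift, incomplete bromide sequestration slowing the cationic pathway, or insufficient facial selectivity at C5′. The fallback sets out from bromide 15 and comes back to the route at alcohol 18; it makes the same C4′–C3′ bond by an epoxide opening. Bought (2E,6E)-farnesal should give, with trimethylsulfonium iodide and KOt-Bu in DMSO/THF (Corey–Chaykovsky epoxidation), racemic 2-[(1E,5E)-2,6,10-trimethylundeca-1,5,9-trien-1-yl]oxirane F1. Jacobsen hydrolytic kinetic resolution with 0.55 equiv H2O and the antipode of N,N′-bis(3,5-di-tert-butylsalicylidene)cyclohexane-1,2-diaminocobalt acetate (trivalent cobalt) that hydrolyses the (S)-epoxide should leave (2R)-2-[(1E,5E)-2,6,10-trimethylundeca-1,5,9-trien-1-yl]oxirane F2. Bromide 15 with t-BuLi (Et2O, −78 °C) should give, with retention of geometry, [(2Z)-4-(2,5-dimethoxy-3-methylphenyl)but-2-en-2-yl]lithium F3. F3 is added to F2 in THF/DMPU (−40 to 0 °C) without copper salt or Lewis acid, so that SN2 attack at the unsubstituted ring carbon should prevail over allylic opening and over SN2′ attack at the fully substituted C7′. Aqueous work-up then gives 18 directly with the C5′ configuration carried by the epoxide.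

2. Step 11. What may go wrong: acid-promoted ionisation and allylic transposition of the C5′ allylic alcohol, or oxidation of the side chain, in the acidic ceric medium. The fallback sets out from bromide 15 and comes back to the route at target 20; it unmasks the hydroquinone before the sensitive alcohol exists and ends with a fluoride deprotection. Bromide 15 with (NH4)2Ce(NO3)6 in MeCN/H2O should give 2-[(2E)-3-bromobut-2-en-1-yl]-6-methylcyclohexa-2,5-diene-1,4-dione F4, and Na2S2O4 should reduce it to 2-[(2E)-3-bromobut-2-en-1-yl]-6-methylbenzene-1,4-diol F5. Silylation with i-Pr3SiOSO2CF3 and 2,6-lutidine should give the bis(triisopropylsilyl) ether {2-[(2E)-3-bromobut-2-en-1-yl]-6-methyl-1,4-phenylene}bis(oxy)bis[tri(propan-2-yl)silane] F6. F6 is coupled with boronate 7 and CH2=CHMgBr under the conditions of step 10 to give the bis(triisopropylsilyl)-protected allylic boronate F7 (not isolated), which is oxidised with NaBO3·4H2O in THF/H2O, mild enough to spare the aryl silyl ethers, to the bis(triisopropylsilyl)-protected (5S)-alcohol F8. Bu4NF buffered with AcOH (THF, 0 °C, argon) then removes both silyl groups to give 20.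

3. Step 9. What may go wrong: incomplete equilibration of the alkenylzirconium, so that the regioisomer with the metal on the benzyl-side carbon carries through to an isomeric bromide that is hard to separate. The fallback sets out from benzylic bromide 12 and comes back to the route at bromide 15; the regiochemistry is fixed by the constitution of a dihaloalkene instead of by equilibration. Zinc insertion into 12 (Zn dust, LiCl, THF) should give (2,5-dimethoxy-3-methylbenzyl)zinc bromide F9. Propyne and IBr (CH2Cl2, −78 °C; anti addition with iodine on the terminal carbon) should give (1E)-2-bromo-1-iodoprop-1-ene F10. Negishi coupling of F9 with F10 catalysed by Pd(PPh3)4 should occur at the C–I bond, which adds oxidatively faster than C–Br, with retention of geometry, to give 15.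

**Further compounds**

F1 | step 10 | racemic 2-[(1E,5E)-2,6,10-trimethylundeca-1,5,9-trien-1-yl]oxirane | CC(C)=CCC/C(C)=C/CC/C(C)=C/C1CO1
F2 | step 10 | (2R)-2-[(1E,5E)-2,6,10-trimethylundeca-1,5,9-trien-1-yl]oxirane | CC(C)=CCC/C(C)=C/CC/C(C)=C/[C@@H]1CO1
F3 | step 10 | [(2Z)-4-(2,5-dimethoxy-3-methylphenyl)but-2-en-2-yl]lithium | C/C([Li])=C\Cc1cc(OC)cc(C)c1OC
F4 | step 11 | 2-[(2E)-3-bromobut-2-en-1-yl]-6-methylcyclohexa-2,5-diene-1,4-dione | C/C(Br)=C\CC1=CC(=O)C=C(C)C1=O
F5 | step 11 | 2-[(2E)-3-bromobut-2-en-1-yl]-6-methylbenzene-1,4-diol | C/C(Br)=C\Cc1cc(O)cc(C)c1O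
F6 | step 11 | {2-[(2E)-3-bromobut-2-en-1-yl]-6-methyl-1,4-phenylene}bis(oxy)bis[tri(propan-2-yl)silane] | C/C(Br)=C\Cc1cc(O[Si](C(C)C)(C(C)C)C(C)C)cc(C)c1O[Si](C(C)C)(C(C)C)C(C)C
F7 | step 11 | 2-[(2E,5S,6E,10E)-1-{3-methyl-2,5-bis[tri(propan-2-yl)silyloxy]phenyl}-3,7,11,15-tetramethylhexadeca-2,6,10,14-tetraen-5-yl]-4,4,5,5-tetramethyl-1,3,2-dioxaborolane | CC(C)=CCC/C(C)=C/CC/C(C)=C/[C@@H](B1OC(C)(C)C(C)(C)O1)C/C(C)=C/Cc1cc(O[Si](C(C)C)(C(C)C)C(C)C)cc(C)c1O[Si](C(C)C)(C(C)C)C(C)C
F8 | step 11 | (2E,5S,6E,10E)-1-{3-methyl-2,5-bis[tri(propan-2-yl)silyloxy]phenyl}-3,7,11,15-tetramethylhexadeca-2,6,10,14-tetraen-5-ol | CC(C)=CCC/C(C)=C/CC/C(C)=C/[C@@H](O)C/C(C)=C/Cc1cc(O[Si](C(C)C)(C(C)C)C(C)C)cc(C)c1O[Si](C(C)C)(C(C)C)C(C)C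
F9 | step 9 | (2,5-dimethoxy-3-methylbenzyl)zinc bromide | Br[Zn]Cc1cc(OC)cc(C)c1OC
F10 | step 9 | (1E)-2-bromo-1-iodoprop-1-ene | C/C(Br)=C\I
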